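Read the two earlier runs row against row before you charge anything.

| setting | Friday's | Saturday's | dusk | autumn | midnight |
|---|---|---|---|---|---|
| electrophile | 0.27 M | 0.80 M | 0.40 M | 0.40 M | 0.40 M |
| free base | 0.50 equiv | 0.50 equiv | 0.500 equiv | 0.650 equiv | 0.850 equiv |
| solid nucleophile | 2 equiv | 2 equiv | 2.00 equiv | 2.00 equiv | 2.00 equiv |
| remark | run made earlier | run made earlier |  |  |  |
| time |  |  | 4.0 min | 4.0 min | 4.0 min |

| run | time / s | electrophile / % | target / % |
|---|---|---|---|
| Friday's | 12.0 | 98.5 | 0.3 |
| Friday's | 25.0 | 98.0 | 2.4 |
| Friday's | 40.0 | 96.1 | 3.4 |
| Friday's | 50.0 | 95.2 | 5.8 |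
| Saturday's | 10.0 | 99.7 | 1.2 |
| Saturday's | 15.0 | 97.9 | 1.7 |
| Saturday's | 30.0 | 97.6 | 2.8 |
| Saturday's | 50.0 | 95.3 | 5.2 |

(standard deviation of a reading: 0.5 percentage points)

- at the start none of the solid nucleophile is in solution

1. part of the electrophile that has reacted at the end, dusk
2. part of the electrophile that has reacted at the end, autumn
3. part of the electrophile that has reacted at the end, midnight
4. what raising the equivalents of free base from its lowest to its highest value here does to the part of the electrophile that has reacted (changes below 5 percentage points count as none) (no change / it falls / it rises)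

Take the last rows, at 50.0 s. Friday's run, at 0.27 M, leaves 95.2% of its electrophile. Saturday's run, at 0.80 M, leaves 95.3%. That gap of 0.1 percentage points is smaller than the scatter of 0.5 points. So these two rows show no dependence of the fraction lost on the starting concentration.

Now set the columns side by side. Target reaches 5.8% on Friday and 5.2% on Saturday, while the electrophile has lost 4.8 points and 4.7 points. I read no side channel of the electrophile there.

Turn each last row into a fraction per minute: 0.0590 min⁻¹ on Friday, 0.0578 min⁻¹ on Saturday. Take the mean, 0.0584 min⁻¹, and call it the loss constant, the fraction of the remaining electrophile that goes per minute. It is a reading and carries the scatter of those rows. I treat the loss as pseudo-first-order decay. It fits a solid that dissolves fast and holds its dissolved part at one level.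

Both runs hold free base at 0.50 equiv, so they say nothing about raising it. That is my risk. I still reckon 20.8% reacted after 4.0 min in each flask, with no change.

The forecast gives 21.5% for dusk, 21.5% for autumn and 21.5% for midnight, and no change, holding that “Conversion is therefore independent of concentration”. Its figure is above mine.

Dusk gives 21.8%, autumn 21.8% and midnight 21.8%: no change, a change of 0 points.

    electrophile + nucleophile → acid set free + target (k = 0.0650 L mol⁻¹ s⁻¹)
    nucleophile + acid set free ⇌ protonated nucleophile, settled at all times (K = 190 L mol⁻¹)
    acid set free + free base ⇌ salt of the base, settled at all times (K = 13.0 L mol⁻¹)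
    solid nucleophile ⇌ nucleophile, rate k4*(cs4 - [nucleophile]) while solid is left; crystals form when [nucleophile] > cs4 (solubility = 17.0 mM, k = 0.550 s⁻¹)
    2 free base → self-condensation product (k = 0.200 L mol⁻¹ s⁻¹)

In autumn at 1.72 min, the step of electrophile with nucleophile has a half-life of 0.49 min for the dissolved nucleophile, while dissolving alone closes the gap to saturation with a half-time of 0.0210 min. Autumn's nucleophile stands at 93.9% of saturation at 4.00 min. Over 4.0 min, the loss constant of 0.0584 min⁻¹ gives 20.8% for autumn, against 21.8%. Over 15 min, in the same flask read later, it gives 58.4%, and that flask holds 61.0% reacted.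

The readings are calculated from invented constants, noise included.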